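**Retrosynthetic overview**

- Feature: ring B carries its ether oxygen (C1') and its hydroxyl (C2') on neighbouring carbons, with bromine on C3' to C6'. This is the 1,2-difunctionalisation pattern of symmetric tetrabromobenzyne. The C1' oxygen is one oxygen of a catechol, which becomes ring A (C6 ether oxygen, C1 OH, Br at C2 and C4).
- Building blocks: tetrabromophthalic anhydride 1 → imide 2 → anthranilic acid 3 (Hofmann); catechol 4 + boric acid 5 + KOH → borate 6.
- Key disconnection (C1'–O and C2'–O of ring B): 3 → diazonium carboxylate 7 → aryne 8, which inserts into a B–O bond of 6 to give spiroborate 9; C–B oxidation then gives the diaryl ether diol 10.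
- Last disconnection (the two C–Br bonds of ring A): 10 + 2 Br2 → target 11.
- Ring order: no ring is formed, since rings A and B are bought as catechol and the anhydride. The target has no stereocentre and its diaryl ether axis rotates freely, so it is treated as achiral.

Key step: step 4

**Route**

Step 1
Reactants: 1 tetrabromophthalic anhydride
Product: 2 4,5,6,7-tetrabromoisoindoline-1,3-dione (tetrabromophthalimide)
Conditions: NH4OAc, AcOH, reflux
Reagents that add atoms: ammonium acetate, CC(=O)[O-].[NH4+]
Why: Imide formation from a cyclic anhydride (ammonolysis to the phthalamic acid, then thermal cyclodehydration); the electron-poor anhydride acylates ammonia readily and the aryl bromides are inert in hot acetic acid.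

Step 2
Reactants: 2 4,5,6,7-tetrabromoisoindoline-1,3-dione
Product: 3 2-amino-3,4,5,6-tetrabromobenzoic acid (tetrabromoanthranilic acid)
Conditions: NaOH, H2O, 0 °C; NaOBr (from Br2, NaOH, 1.0 equiv), 0 → 75 °C; then HCl, 0 °C
Reagents that add atoms: sodium hydroxide, [Na+].[OH-]
Why: Hofmann rearrangement: hydroxide opens the imide to the phthalamate, whose primary amide is N-brominated and rearranges to the isocyanate, and hydrolysis with loss of CO2 leaves the amine beside the carboxylate, the classical access to tetrahaloanthranilic acids.

Step 3
Reactants: 4 catechol (2 equiv), 5 boric acid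
Product: 6 potassium bis(catecholato)borate
Conditions: KOH (1 equiv), H2O, N2, 90 °C; crystallise; dry at 120 °C under vacuum
Reagents that add atoms: potassium hydroxide, [K+].[OH-]
Why: Chelate esterification of boric acid by two catechols gives the tetracoordinate spiroborate, favoured by its two five-membered dioxaborole rings and crystallising as the potassium salt.

Step 4
Reactants: 3 2-amino-3,4,5,6-tetrabromobenzoic acid, 6 potassium bis(catecholato)borate
Product: 10 3,4,5,6-tetrabromo-2-(2-hydroxyphenoxy)phenol, via tetrabromobenzenediazonium carboxylate 7 (not isolated), via tetrabromobenzyne 8 (not isolated), via potassium spiro aryl borate 9 (not isolated)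
Conditions: 6 (2.5 equiv), 18-crown-6, 4 Å MS, 3-methylbutyl nitrite, ClCH2CH2Cl, 60 °C, 3 in THF added slowly; then 30% H2O2, aq NaOH, THF, 0 °C; then aq HCl
Reagents that add atoms: hydrogen peroxide, OO
Why: Proposed new method: aprotic diazotisation of 3 gives 7, which loses N2 and CO2 to the aryne 8; a borate oxygen of 6 adds to one aryne carbon (C1'), and the aryl anion created at C2' attacks the adjacent boron through a four-centre transition state while the weakened B–O(oxonium) bond gives way, so that 8 is inserted into a B–O bond to give 9, after which alkaline H2O2 triggers the 1,2-shift of C2' from boron to oxygen and hydrolysis of all B–O bonds, leaving C2'–OH and the ring A phenol. The closest known reaction types are aryne σ-bond insertions into N–Si, S–Sn and O–H bonds, the generation of tetrahalobenzynes from tetrahaloanthranilic acids with alkyl nitrites, the capture of aryl anions by borate esters and the oxidation of arylboron compounds with H2O2. No ring survives the step: the seven-membered borate ring of 9 closes by the intramolecular attack of C2' on boron and is opened again in the oxidation, and no stereocentre is formed. Regioselectivity is not an issue because 8 is symmetric and both aryne carbons are flanked by bromine. The step needs oxygen attack to outrun (4+2) addition of 8 to the catecholate rings and azo coupling of 7, which the anionic oxygen nucleophile, the excess of 6 and the slow addition of 3 are meant to secure. It also needs boron capture to outrun protonation of the C2' anion by the water and alcohol released in the diazotisation, which the intramolecular four-centre collapse and the molecular sieves are meant to secure.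

Step 5
Reactants: 10 3,4,5,6-tetrabromo-2-(2-hydroxyphenoxy)phenol
Product: 11 3,4,5,6-tetrabromo-2-(3,5-dibromo-2-hydroxyphenoxy)phenol (target)
Conditions: Br2 (2.0 equiv), AcOH, 15–20 °C
Reagents that add atoms: bromine, BrBr
Why: Electrophilic aromatic bromination: ring B has no C–H left, and ring A should react para and then ortho to its free hydroxyl (C4, then C2), which is a stronger donor than the oxygen shared with the electron-poor ring B; the stoichiometry and the deactivation by two bromines should leave C3 and C5 untouched.

**Compound list**

1 | tetrabromophthalic anhydride (4,5,6,7-tetrabromo-2-benzofuran-1,3-dione) | O=C1OC(=O)c2c(Br)c(Br)c(Br)c(Br)c12 | starting material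
2 | 4,5,6,7-tetrabromoisoindoline-1,3-dione (tetrabromophthalimide) | O=C1NC(=O)c2c(Br)c(Br)c(Br)c(Br)c12 | intermediate
3 | 2-amino-3,4,5,6-tetrabromobenzoic acid | Nc1c(Br)c(Br)c(Br)c(Br)c1C(=O)O | intermediate
4 | catechol (benzene-1,2-diol) | Oc1ccccc1O | starting material
5 | boric acid | OB(O)O | starting material
6 | potassium bis(catecholato)borate | [K+].c1ccc2c(c1)O[B-]1(O2)Oc2ccccc2O1 | intermediate
7 | 3,4,5,6-tetrabromobenzenediazonium-2-carboxylate (inner salt) | N#[N+]c1c(Br)c(Br)c(Br)c(Br)c1C(=O)[O-] | intermediate
8 | tetrabromobenzyne (3,4,5,6-tetrabromo-1,2-didehydrobenzene) | BrC1=C(Br)C(Br)=C(Br)C#C1 | intermediate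
9 | potassium spiroborate: boron bound to C2' of the tetrabromoarene, to the second oxygen of the bridging catechol (seven-membered ring C2'–C1'–O–C–C–O–B) and to both oxygens of the other catecholate | [K+].Brc1c(Br)c(Br)c(Br)c2c1[B-]1(Oc3ccccc3O1)Oc1ccccc1O2 | intermediate
10 | 3,4,5,6-tetrabromo-2-(2-hydroxyphenoxy)phenol | Oc1ccccc1Oc1c(O)c(Br)c(Br)c(Br)c1Br | intermediate
11 | 3,4,5,6-tetrabromo-2-(3,5-dibromo-2-hydroxyphenoxy)phenol | Oc1c(Br)cc(Br)cc1Oc1c(O)c(Br)c(Br)c(Br)c1Br | target

**Summary**

Total step count: 5. Longest linear sequence: 4 steps (steps 1, 2, 4, 5); step 3 is a one-step side branch.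

Steps most likely to fail:

1. Step 4 (proposed new method). The aryne may add across a catecholate ring in a (4+2) sense, or the diazonium carboxylate may azo-couple with the electron-rich borate, before oxygen attack occurs. The C2' anion may also be protonated before it reaches boron, which would give an ether without the C2' oxygen. Fallback by known chemistry, setting out from catechol 4 and coming back at 10: catechol 4 is brominated exhaustively (Br2, 4 equiv, AcOH/CHCl3) to 3,4,5,6-tetrabromobenzene-1,2-diol F1. Its monophenoxide (K2CO3, DMAc, 110 °C, F1 in excess) displaces fluoride from 2-fluorobenzaldehyde by nucleophilic aromatic substitution to give 2-(2,3,4,5-tetrabromo-6-hydroxyphenoxy)benzaldehyde F2. Baeyer–Villiger (Dakin-type) oxidation with mCPBA in CH2Cl2 gives 2-(2,3,4,5-tetrabromo-6-hydroxyphenoxy)phenyl formate F3, which HCl in MeOH cleaves to 10.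

2. Step 2. Hydroxide may displace an activated ring bromine during the warm alkaline phase, excess hypobromite may N-brominate the product, and the anthranilic acid may decarboxylate on acidification. Fallback setting out from anhydride 1 and coming back at 3 (it also bypasses step 1): 1 is heated with trimethylsilyl azide (toluene, 90 °C). The acyl azide formed by ring opening undergoes Curtius rearrangement and the isocyanate is trapped by the neighbouring silyl carboxylate, giving after aqueous work-up 5,6,7,8-tetrabromo-1H-3,1-benzoxazine-2,4-dione (tetrabromoisatoic anhydride) F4. Cold aqueous NaOH followed by HCl opens it with loss of CO2 to 3.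

3. Step 5. Bromination may run on to C5 or C3 of ring A, or begin para to the ether oxygen, giving isomers that are hard to separate. Fallback setting out from catechol 4 and coming back at 11, in which ring A arrives already brominated: 1,3-dibromo-5-fluorobenzene is deprotonated between F and Br with LDA (THF, −78 °C) and formylated with DMF to 2,4-dibromo-6-fluorobenzaldehyde F5. 3,4,5,6-Tetrabromobenzene-1,2-diol F1 (from 4 as in the fallback for step 4) displaces the fluoride (K2CO3, DMAc, 90 °C) to give 2,4-dibromo-6-(2,3,4,5-tetrabromo-6-hydroxyphenoxy)benzaldehyde F6. mCPBA in CH2Cl2 converts it into 2,4-dibromo-6-(2,3,4,5-tetrabromo-6-hydroxyphenoxy)phenyl formate F7, and HCl in MeOH releases 11.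

**Further compounds**

F1 | step 4 | 3,4,5,6-tetrabromobenzene-1,2-diol | Oc1c(O)c(Br)c(Br)c(Br)c1Br
F2 | step 4 | 2-(2,3,4,5-tetrabromo-6-hydroxyphenoxy)benzaldehyde | O=Cc1ccccc1Oc1c(O)c(Br)c(Br)c(Br)c1Br
F3 | step 4 | 2-(2,3,4,5-tetrabromo-6-hydroxyphenoxy)phenyl formate | O=COc1ccccc1Oc1c(O)c(Br)c(Br)c(Br)c1Br
F4 | step 2 | 5,6,7,8-tetrabromo-1H-3,1-benzoxazine-2,4-dione | O=C1Nc2c(Br)c(Br)c(Br)c(Br)c2C(=O)O1
F5 | step 5 | 2,4-dibromo-6-fluorobenzaldehyde | O=Cc1c(F)cc(Br)cc1Br
F6 | step 5 | 2,4-dibromo-6-(2,3,4,5-tetrabromo-6-hydroxyphenoxy)benzaldehyde | O=Cc1c(Br)cc(Br)cc1Oc1c(O)c(Br)c(Br)c(Br)c1Br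
F7 | step 5 | 2,4-dibromo-6-(2,3,4,5-tetrabromo-6-hydroxyphenoxy)phenyl formate | O=COc1c(Br)cc(Br)cc1Oc1c(O)c(Br)c(Br)c(Br)c1Br
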